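If no step of the scheme removes the living chain L, the average length in a flask is the monomer G turned into chain units E divided by the chains begun, so the count of chains is the quantity to reckon.

    G + Q → L + E (k1 = 0.23 L mol⁻¹ s⁻¹)
    G + L → E + L, rate k2*[L]*[G] (k2 = 22 L mol⁻¹ s⁻¹)
    Z → Q (k3 = 0.051 s⁻¹)
    2 Q → Q2 (k4 = 520 L mol⁻¹ s⁻¹)

- blue: G 0.10 M; Z 1.8 mol%; time 20 min
- ochre: G 0.10 M; Z 1 mol%; time 20 min

- where a step has two of a species, its rate is k times that concentration squared, and two are used at each turn
- the average divides the monomer in chains by the number of chains begun, living and dead together
- run time (blue): 20 min

* which of the two ends with the longer chains by the average number of monomer units in a chain (chains begun, living or dead) ("neither" if they lie within 10%) (blue / ochre / neither)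
* average number of monomer units in a chain (chains begun, living or dead) at the end, blue
* average number of monomer units in a chain (chains begun, living or dead) at the end, ochre

Z feeds the initiating species Q with a half-life of 0.227 min, and Q has two exits: capture by G, which begins a chain, and pairing to the dead Q2. Call kd the constant of Z, kc that of capture and kp that of pairing. Per Q, capture is a pseudo-first-order constant kc[G], 0.0230 s⁻¹ at the charge of blue, while pairing is two kp[Q] and so depends on Q itself. Where feed balances pairing, [Q] is the square root of kd[Z] over two kp. For the 0.00180 M of Z in blue this is 2.97 × 10⁻⁴ M as the feed begins, and pairing per Q is then 0.309 s⁻¹, faster than capture.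

The comparison drifts, since [Q] falls as the square root of [Z], and on this reckoning capture in blue draws level with pairing at 1.70 min. Summing capture over that decline, with G held at its charge, gives the first [Q] times kc[G] times two over kd. For blue that is 2.68 × 10⁻⁴ M; this chain count C, the capture summed while pairing sets [Q], grows as the square root of the Z charge at fixed G, so ochre has 2.00 × 10⁻⁴ M.

The chains together then consume G with the first-order constant k2·C, a half-life of 1.96 min in blue and 2.63 min in ochre. The 20 min run spans 10.2 of these in blue and 7.60 in ochre, so conversion is taken as nearly full in both. This reckoning therefore gives lengths of 373 for blue and 501 for ochre. With G in blue halving at 1.96 min against a crossing at 1.70 min, holding G at its charge puts the C of blue on the high side and its length on the low side.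

The forecast says ochre, with 435 for blue and 570 for ochre, on the ground that “Q is lost mostly by pairing”; its blue length is longer than this reckoning's.

The simulation gives ochre, with 417 for blue and 551 for ochre, so the forecast's answers hold within tolerance. At 20.0 min, blue holds L at 2.39 × 10⁻⁴ M and ochre at 1.80 × 10⁻⁴ M, and C stands above these by factors of 1.12 and 1.11. The neighbouring flask is blue with G at 0.17 M and the same loading. There C is 5.94 × 10⁻⁴ M and the length 286. The simulated neighbour holds L at 4.69 × 10⁻⁴ M, a factor of 1.27 below C, and its length reads 363.

(The rate constants were set for the occasion, and the outcome is calculated.)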